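The strategy rests on the C3(O)–C4(H)(CH3)–C5(quaternary CH3) triad of ring A. Ring A (C1–C5, C10) is not built as a cyclohexane: it is taken from the cyclopentanone of (S)-Hajos–Parrish ketone, whose carbonyl carbon (future C3) is bonded directly to the methyl-bearing quaternary carbon (future C5). Addition of a 1-(phenylseleno)ethyl carbanion gives a cis-hydrindane β-hydroxy selenide; in the key step a seleno-semipinacol 1,2-shift moves C5 from C3 to the new carbon, which inserts C4 with its methyl, enlarges the five-membered ring to ring A, regenerates the C3 carbonyl and sets the vicinal C4/C5 dimethyl array in one operation. Ring B is then oxidised and the side-chain acid attached last.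

Key step: step 5

Remark: eremophilane numbering is used for all decalins (ring A: C1–C4, C5, C10; ring B: C5–C10; C14 is the methyl on C5, C15 the methyl on C4, C11–C13 the three-carbon unit on C7; "11,12,13-trinor" means that unit is absent). β denotes the face of the C5 methyl. The target is read as (3R,4R,5R,7R,9R,10S) with a (2E,5R) side chain carrying a (Z)-2-methylbut-2-enoate (angelate).

**Route**

Step 1
Reactants: 1 (S)-Hajos–Parrish ketone, (7aS)-7a-methyl-2,3,7,7a-tetrahydro-1H-indene-1,5(6H)-dione
Product: 2 cis-fused (3aR,7aS)-7a-methylhexahydro-1H-indene-1,5(4H)-dione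
Conditions: H2 (1 atm), 10% Pd/C, EtOAc, rt
Reagents that add atoms: none
Why: Heterogeneous hydrogenation of the enone C=C should deliver hydrogen to the face that gives the cis-hydrindane, the usual outcome for this bicyclic enone, which places the future C10–H syn to the angular methyl.

Step 2
Reactants: 2 cis-fused (3aR,7aS)-7a-methylhexahydro-1H-indene-1,5(4H)-dione
Product: 3 (3a'R,7a'S)-7a'-methylhexahydrospiro[1,3-dioxolane-2,5'-inden]-1'(4'H)-one (dioxolane on the six-ring ketone)
Conditions: ethylene glycol (1.1 equiv), PPTS (cat.), benzene, reflux, Dean–Stark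
Reagents that add atoms: ethylene glycol, OCCO
Why: Chemoselective ketalisation should take place at the unhindered cyclohexanone and leave the neopentylic cyclopentanone next to the quaternary carbon free; no stereocentre is formed.

Step 3
Reactants: 4 acetaldehyde; 5 benzeneselenol (2 equiv in all)
Product: 6 1,1-bis(phenylseleno)ethane
Conditions: PhSeH (2 equiv), ZnCl2 (0.5 equiv), CH2Cl2, 0 °C to rt
Reagents that add atoms: benzeneselenol (the second equivalent of 5), [SeH]c1ccccc1
Why: Lewis-acid-promoted selenoacetalisation should condense the aldehyde with two equivalents of the selenol, with loss of water, to give the selenoacetal that serves as the C4/C15 donor.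

Step 4
Reactants: 3 (3a'R,7a'S)-7a'-methylhexahydrospiro[1,3-dioxolane-2,5'-inden]-1'(4'H)-one; 6 1,1-bis(phenylseleno)ethane
Product: 8 β-hydroxy selenide (3a'R,7a'S)-7a'-methyl-1'-[1-(phenylseleno)ethyl]octahydrospiro[1,3-dioxolane-2,5'-inden]-1'-ol (mixture of diastereomers at C1' and at the CHSe carbon), via 1-lithio-1-(phenylseleno)ethane 7 (not isolated)
Conditions: n-BuLi, THF, −78 °C; then 3, −78 °C; NH4Cl (aq)
Reagents that add atoms: none
Why: Selenium–lithium exchange gives a weakly basic, strongly nucleophilic α-selenoalkyllithium that should add 1,2 to the hindered, enolisable cyclopentanone; the carbinol stereocentre is destroyed and the CHSe stereocentre corrected in step 5, so neither needs control.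

Step 5
Reactants: 8 β-hydroxy selenide (3a'R,7a'S)-7a'-methyl-1'-[1-(phenylseleno)ethyl]octahydrospiro[1,3-dioxolane-2,5'-inden]-1'-ol
Product: 10 8,8-(ethylenedioxy)-11,12,13-trinor-10βH-eremophilan-3-one (cis-decalin, 4β,5β-dimethyl), via selenonium alkoxide betaine 9 (not isolated)
Conditions: TlOEt, CHCl3, rt; then NaOMe (cat.), MeOH, rt
Reagents that add atoms: none
Why: Dichlorocarbene (from TlOEt and CHCl3) is trapped at selenium to give a selenonium ylide, proton transfer from the tertiary hydroxyl gives betaine 9, and its alkoxide pushes the C3–C5 bond onto C4 as PhSeCHCl2 leaves, so that the carbonyl returns at C3 and C4 is inserted between C3 and C5. The closest known reaction type is the ring enlargement of β-hydroxy selenides, a seleno-semipinacol (Tiffeneau–Demjanov-type) 1,2-shift. Ring A is not closed end to end but arises by one-carbon enlargement of the cyclopentane (C5, C3, C2, C1, C10) through a 1,2-alkyl shift with retention at the migrating quaternary C5, so the C5 stereocentre and the cis ring fusion are carried over unchanged. The new stereocentre C4 forms with inversion at the selenium-bearing carbon from each diastereomer of 8 and is then converged by enolisation (NaOMe) to the 4β-methyl epimer, which is equatorial on ring A in the conformer that keeps the C8 dioxolane free of 1,3-diaxial contacts. The step needs migration of the quaternary C5 in preference to the C2 methylene, which the higher migratory aptitude of the more substituted, electron-richer carbon toward the electron-poor C4 should secure, and it needs the carbon shift to outrun epoxide closure by the alkoxide, which the carbene-based activation of selenium without external strong base should favour.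

Step 6
Reactants: 10 8,8-(ethylenedioxy)-11,12,13-trinor-10βH-eremophilan-3-one
Product: 12 3α-hydroxy-11,12,13-trinor-10βH-eremophilan-8-one, via hydroxy ketal 11 (not isolated)
Conditions: Li, NH3(l), THF, EtOH, −78 °C; NH4Cl; then 1 M HCl, THF, rt
Reagents that add atoms: water, O
Why: Dissolving-metal (Birch-type) reduction of the C3 ketone should give the thermodynamically favoured equatorial 3α-alcohol (trans to the C4 methyl), whereas hydride reagents would avoid the syn-axial C5 methyl and give the axial epimer; aqueous acid then hydrolyses the dioxolane.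

Step 7
Reactants: 12 3α-hydroxy-11,12,13-trinor-10βH-eremophilan-8-one
Product: 13 3α-(triethylsilyloxy)-11,12,13-trinor-10βH-eremophilan-8-one
Conditions: TESCl, imidazole, DMF, 0 °C to rt
Reagents that add atoms: chlorotriethylsilane (TESCl), CC[Si](Cl)(CC)CC
Why: Standard silylation of the secondary alcohol; the acid-labile TES ether is chosen so that it can later be removed beside a TBS ether.

Step 8
Reactants: 13 3α-(triethylsilyloxy)-11,12,13-trinor-10βH-eremophilan-8-one
Product: 14 8-(tert-butyldimethylsilyloxy)-3α-(triethylsilyloxy)-11,12,13-trinor-10βH-eremophil-8(9)-ene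
Conditions: TBSOTf, Et3N, CH2Cl2, 0 °C to rt
Reagents that add atoms: tert-butyldimethylsilyl triflate (TBSOTf), CC(C)(C)[Si](C)(C)OS(=O)(=O)C(F)(F)F
Why: Soft enolisation and O-silylation under equilibrating conditions should place the enol double bond toward the ring-fusion side (C8=C9), as cis-fused, 5β-steroid-like 3-keto systems do, and not toward C7.

Step 9
Reactants: 14 8-(tert-butyldimethylsilyloxy)-3α-(triethylsilyloxy)-11,12,13-trinor-10βH-eremophil-8(9)-ene
Product: 16 9β-(tert-butyldimethylsilyloxy)-3α-(triethylsilyloxy)-11,12,13-trinor-10βH-eremophilan-8-one, via siloxy epoxide 15 (not isolated)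
Conditions: mCPBA (1.05 equiv), NaHCO3, CH2Cl2, −20 °C to rt
Reagents that add atoms: meta-chloroperbenzoic acid (mCPBA), OOC(=O)c1cccc(Cl)c1
Why: Rubottom oxidation: the enol ether should be epoxidised from the convex β-face of the cis-decalin (the α-face is shielded by ring A, whose C4 is axial on ring B), and a 1,4-silyl shift of the siloxy epoxide gives the 9β-silyloxy ketone, which sets C9.

Step 10
Reactants: 16 9β-(tert-butyldimethylsilyloxy)-3α-(triethylsilyloxy)-11,12,13-trinor-10βH-eremophilan-8-one
Product: 17 9β-(tert-butyldimethylsilyloxy)-11-hydroxy-3α-(triethylsilyloxy)-10βH-eremophilan-8-one (7β-(2-hydroxypropan-2-yl))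
Conditions: LiN(iPr)2, THF, −78 °C; ZnCl2; acetone, −78 to −40 °C; NH4Cl (aq)
Reagents that add atoms: acetone, CC(C)=O
Why: Kinetic deprotonation should occur at the C7 methylene (the C9 methine is shielded by its silyloxy group) and the zinc-mediated aldol addition to acetone should come from the convex β-face, giving the equatorial 7β-adduct, which is also the thermodynamic epimer.

Step 11
Reactants: 17 9β-(tert-butyldimethylsilyloxy)-11-hydroxy-3α-(triethylsilyloxy)-10βH-eremophilan-8-one
Product: 18 9β-(tert-butyldimethylsilyloxy)-3α-(triethylsilyloxy)-10βH-eremophil-11-en-8-one (7β-isopropenyl)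
Conditions: SOCl2, pyridine, CH2Cl2, −30 to 0 °C
Reagents that add atoms: none
Why: Dehydration of the tertiary alcohol through its chlorosulfite by E2 elimination should take a proton from one of the six accessible methyl hydrogens and not the hindered tertiary C7–H, giving the non-conjugated isopropenyl alkene in a cold, weakly basic medium that should not isomerise it.

Step 12
Reactants: 18 9β-(tert-butyldimethylsilyloxy)-3α-(triethylsilyloxy)-10βH-eremophil-11-en-8-one
Product: 19 9β-(tert-butyldimethylsilyloxy)-3α-hydroxy-10βH-eremophil-11-en-8-one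
Conditions: PPTS (cat.), EtOH, 0 °C to rt
Reagents that add atoms: none
Why: Mild acid-catalysed solvolysis should cleave the secondary TES ether selectively beside the far more stable TBS ether, without touching the β,γ-unsaturated ketone.

Step 13
Reactants: 20 (R)-pent-4-en-2-ol; 21 angelic acid, (Z)-2-methylbut-2-enoic acid
Product: 23 (R)-pent-4-en-2-yl (Z)-2-methylbut-2-enoate, via angelic 2,4,6-trichlorobenzoic anhydride 22 (not isolated)
Conditions: 2,4,6-trichlorobenzoyl chloride, Et3N, toluene, rt; then 20, toluene, 80 °C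
Reagents that add atoms: none
Why: Yamaguchi-type esterification through the mixed anhydride without a nucleophilic catalyst should retain the (Z)-geometry of the angelate, and acylation at oxygen leaves the carbinol stereocentre untouched.

Step 14
Reactants: 23 (R)-pent-4-en-2-yl (Z)-2-methylbut-2-enoate; 24 acrylic acid
Product: 25 (2E,5R)-5-{[(Z)-2-methylbut-2-enoyl]oxy}hex-2-enoic acid
Conditions: second-generation Grubbs catalyst RuCl2(=CHPh)(PCy3)(H2IMes) (5 mol %), CH2Cl2, 40 °C
Reagents that add atoms: none
Why: Olefin cross-metathesis of the terminal alkene with acrylic acid should give the (E)-enoic acid, while the trisubstituted, electron-poor angelate alkene is inert to the catalyst.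

Step 15
Reactants: 19 9β-(tert-butyldimethylsilyloxy)-3α-hydroxy-10βH-eremophil-11-en-8-one; 25 (2E,5R)-5-{[(Z)-2-methylbut-2-enoyl]oxy}hex-2-enoic acid
Product: 26 9-O-(tert-butyldimethylsilyl) ether of the target
Conditions: EDC·HCl, DMAP (cat.), CH2Cl2, 0 °C to rt
Reagents that add atoms: none
Why: Steglich-type carbodiimide esterification should acylate the only free hydroxyl (C3) with retention at C3, the C9 hydroxyl being masked as its TBS ether.

Step 16
Reactants: 26 9-O-(tert-butyldimethylsilyl) ether of the target
Product: 27 CNP0210874.1, (3R,4R,5R,7R,9R,10S)-9-hydroxy-8-oxoeremophil-11-en-3-yl (2E,5R)-5-{[(Z)-2-methylbut-2-enoyl]oxy}hex-2-enoate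
Conditions: HF·pyridine, pyridine, THF, 0 °C to rt
Reagents that add atoms: none
Why: Buffered fluoride desilylation should free the C9 hydroxyl under weakly acidic conditions that spare the angelate, the enoate and the β,γ-unsaturated ketone.

**Compound list**

1 | (S)-Hajos–Parrish ketone, (7aS)-7a-methyl-2,3,7,7a-tetrahydro-1H-indene-1,5(6H)-dione | C[C@]12CCC(=O)C=C1CCC2=O | starting material
2 | cis-fused (3aR,7aS)-7a-methylhexahydro-1H-indene-1,5(4H)-dione | C[C@]12CCC(=O)C[C@H]1CCC2=O | intermediate
3 | (3a'R,7a'S)-7a'-methylhexahydrospiro[1,3-dioxolane-2,5'-inden]-1'(4'H)-one | C[C@]12CCC3(OCCO3)C[C@H]1CCC2=O | intermediate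
4 | acetaldehyde | CC=O | starting material
5 | benzeneselenol | [SeH]c1ccccc1 | starting material
6 | 1,1-bis(phenylseleno)ethane | CC([Se]c1ccccc1)[Se]c1ccccc1 | intermediate
7 | 1-lithio-1-(phenylseleno)ethane (not isolated) | [Li]C(C)[Se]c1ccccc1 | intermediate
8 | β-hydroxy selenide, (3a'R,7a'S)-7a'-methyl-1'-[1-(phenylseleno)ethyl]octahydrospiro[1,3-dioxolane-2,5'-inden]-1'-ol, diastereomer mixture | C[C@]12CCC3(OCCO3)C[C@H]1CCC2(O)C(C)[Se]c1ccccc1 | intermediate
9 | selenonium alkoxide betaine of 8, Se-(dichloromethyl) (not isolated) | C[C@]12CCC3(OCCO3)C[C@H]1CCC2([O-])C(C)[Se+](C(Cl)Cl)c1ccccc1 | intermediate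
10 | 8,8-(ethylenedioxy)-11,12,13-trinor-10βH-eremophilan-3-one (4β,5β-dimethyl) | C1C[C@@]2(C)[C@H](CCC(=O)[C@@H]2C)CC13OCCO3 | intermediate
11 | 8,8-(ethylenedioxy)-11,12,13-trinor-10βH-eremophilan-3α-ol (not isolated) | C1C[C@@]2(C)[C@H](CC[C@@H](O)[C@@H]2C)CC13OCCO3 | intermediate
12 | 3α-hydroxy-11,12,13-trinor-10βH-eremophilan-8-one | C1C[C@@]2(C)[C@H](CC[C@@H](O)[C@@H]2C)CC1=O | intermediate
13 | 3α-(triethylsilyloxy)-11,12,13-trinor-10βH-eremophilan-8-one | C1C[C@@]2(C)[C@H](CC[C@@H](O[Si](CC)(CC)CC)[C@@H]2C)CC1=O | intermediate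
14 | 8-(tert-butyldimethylsilyloxy)-3α-(triethylsilyloxy)-11,12,13-trinor-10βH-eremophil-8(9)-ene | C1C[C@@]2(C)[C@H](CC[C@@H](O[Si](CC)(CC)CC)[C@@H]2C)C=C1O[Si](C)(C)C(C)(C)C | intermediate
15 | 8β,9β-epoxy-8α-(tert-butyldimethylsilyloxy)-3α-(triethylsilyloxy)-11,12,13-trinor-10βH-eremophilane (not isolated) | C1C[C@@]2(C)[C@H](CC[C@@H](O[Si](CC)(CC)CC)[C@@H]2C)[C@H]3O[C@@]13O[Si](C)(C)C(C)(C)C | intermediate
16 | 9β-(tert-butyldimethylsilyloxy)-3α-(triethylsilyloxy)-11,12,13-trinor-10βH-eremophilan-8-one | C1C[C@@]2(C)[C@H](CC[C@@H](O[Si](CC)(CC)CC)[C@@H]2C)[C@@H](O[Si](C)(C)C(C)(C)C)C1=O | intermediate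
17 | 9β-(tert-butyldimethylsilyloxy)-11-hydroxy-3α-(triethylsilyloxy)-10βH-eremophilan-8-one (7β side chain) | CC(C)(O)[C@H]1C[C@@]2(C)[C@H](CC[C@@H](O[Si](CC)(CC)CC)[C@@H]2C)[C@@H](O[Si](C)(C)C(C)(C)C)C1=O | intermediate
18 | 9β-(tert-butyldimethylsilyloxy)-3α-(triethylsilyloxy)-10βH-eremophil-11-en-8-one (7β-isopropenyl) | C=C(C)[C@H]1C[C@@]2(C)[C@H](CC[C@@H](O[Si](CC)(CC)CC)[C@@H]2C)[C@@H](O[Si](C)(C)C(C)(C)C)C1=O | intermediate
19 | 9β-(tert-butyldimethylsilyloxy)-3α-hydroxy-10βH-eremophil-11-en-8-one | C=C(C)[C@H]1C[C@@]2(C)[C@H](CC[C@@H](O)[C@@H]2C)[C@@H](O[Si](C)(C)C(C)(C)C)C1=O | intermediate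
20 | (R)-pent-4-en-2-ol | C=CC[C@@H](C)O | starting material
21 | angelic acid, (Z)-2-methylbut-2-enoic acid | C/C=C(/C)C(=O)O | starting material
22 | angelic 2,4,6-trichlorobenzoic anhydride (not isolated) | C/C=C(/C)C(=O)OC(=O)c1c(Cl)cc(Cl)cc1Cl | intermediate
23 | (R)-pent-4-en-2-yl (Z)-2-methylbut-2-enoate | C=CC[C@@H](C)OC(=O)/C(C)=C\C | intermediate
24 | acrylic acid | C=CC(=O)O | starting material
25 | (2E,5R)-5-{[(Z)-2-methylbut-2-enoyl]oxy}hex-2-enoic acid | OC(=O)/C=C/C[C@@H](C)OC(=O)/C(C)=C\C | intermediate
26 | 9-O-(tert-butyldimethylsilyl) ether of the target | C=C(C)[C@H]1C[C@@]2(C)[C@H](CC[C@@H](OC(=O)/C=C/C[C@@H](C)OC(=O)/C(C)=C\C)[C@@H]2C)[C@@H](O[Si](C)(C)C(C)(C)C)C1=O | intermediate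
27 | CNP0210874.1, (3R,4R,5R,7R,9R,10S)-9-hydroxy-8-oxoeremophil-11-en-3-yl (2E,5R)-5-{[(Z)-2-methylbut-2-enoyl]oxy}hex-2-enoate | C=C(C)[C@H]1C[C@@]2(C)[C@H](CC[C@@H](OC(=O)/C=C/C[C@@H](C)OC(=O)/C(C)=C\C)[C@@H]2C)[C@@H](O)C1=O | target

**Step count**

Total step count: 16. Longest linear sequence: 13 steps (steps 1, 2, 4 to 12, 15 and 16).

**Steps most likely to fail**

Step 5 (ring enlargement). After activation at selenium the alkoxide may close onto C4 to give a spiro-epoxide, or the C2 methylene may migrate in place of C5, or the secondary selenide may react too slowly with the carbene. The fallback is a β-oxido carbenoid ring enlargement that sets out from ketone 3. 1,1-Dibromoethane is deprotonated with LiN(iPr)2 in THF at −95 °C in the presence of 3, and the resulting 1,1-dibromoethyllithium adds to the carbonyl to give the dibromo carbinol F1. Two equivalents of n-BuLi (THF, −95 to 0 °C) then form the lithium alkoxide carbenoid, whose 1,2-shift with loss of LiBr should again move the more substituted C5 and give the C3/C4 enolate of the enlarged ring. Protonation and the same NaOMe equilibration return to compound 10.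

Step 8 (enol ether formation). Enolisation may turn toward C7 or give a mixture, so that oxygen would later enter at the wrong α-carbon. The fallback reverses the order of the two α-functionalisations and sets out from ketone 13. The zinc-mediated aldol with acetone (LiN(iPr)2, ZnCl2, acetone, THF, −78 °C), reversible and therefore directed to the less hindered C7, gives the 7β-(2-hydroxypropan-2-yl) ketone F2. Its tertiary hydroxyl is capped with TMSCl and imidazole to give the trimethylsilyl ether F3. With C7 now tertiary and shielded, KN(SiMe3)2 (THF, −78 °C) should deprotonate C9, and 2-(phenylsulfonyl)-3-phenyloxaziridine should hydroxylate the enolate from the convex β-face to give the 9β-hydroxy ketone F4. TBSOTf and 2,6-lutidine give the 9β-silyloxy ketone F5, and citric acid in MeOH at 0 °C removes the tertiary TMS ether selectively, which returns to compound 17.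

Step 11 (dehydration). Elimination may run toward C7 and give the conjugated isopropylidene ketone, or ionisation of the tertiary chlorosulfite may give mixtures.

**Further compounds**

F1 | step 5 | (3a'R,7a'S)-1'-(1,1-dibromoethyl)-7a'-methyloctahydrospiro[1,3-dioxolane-2,5'-inden]-1'-ol | C[C@]12CCC3(OCCO3)C[C@H]1CCC2(O)C(C)(Br)Br
F2 | step 8 | 11-hydroxy-3α-(triethylsilyloxy)-10βH-eremophilan-8-one (7β side chain) | CC(C)(O)[C@H]1C[C@@]2(C)[C@H](CC[C@@H](O[Si](CC)(CC)CC)[C@@H]2C)CC1=O
F3 | step 8 | 3α-(triethylsilyloxy)-11-(trimethylsilyloxy)-10βH-eremophilan-8-one | CC(C)(O[Si](C)(C)C)[C@H]1C[C@@]2(C)[C@H](CC[C@@H](O[Si](CC)(CC)CC)[C@@H]2C)CC1=O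
F4 | step 8 | 9β-hydroxy-3α-(triethylsilyloxy)-11-(trimethylsilyloxy)-10βH-eremophilan-8-one | CC(C)(O[Si](C)(C)C)[C@H]1C[C@@]2(C)[C@H](CC[C@@H](O[Si](CC)(CC)CC)[C@@H]2C)[C@@H](O)C1=O
F5 | step 8 | 9β-(tert-butyldimethylsilyloxy)-3α-(triethylsilyloxy)-11-(trimethylsilyloxy)-10βH-eremophilan-8-one | CC(C)(O[Si](C)(C)C)[C@H]1C[C@@]2(C)[C@H](CC[C@@H](O[Si](CC)(CC)CC)[C@@H]2C)[C@@H](O[Si](C)(C)C(C)(C)C)C1=O
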